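**Plan**

- Retrosynthesis: remove the four MOM ethers, then cut the aryl–C(=O) bond at C7 of the benzoxepine (aryllithium plus the Weinreb amide of dihydrocaffeic acid). Next, isomerise the oxepine back to a 2,2-dimethyl-2H-chromene (O1–C2 cut, oxygen returned to the quaternary carbon), take off its two MOM ethers, and cut the chromene to phloroglucinol and prenal.
- Enabling feature: the seven-membered ring O1–C2H2–C3(CH3)=C4H–C5H2, fused at C5a/C9a, is an isoprene unit held between a phenol oxygen and its ortho carbon. It is therefore a constitutional isomer of the 2,2-dimethyl-2H-pyran ring O1–C(CH3)2–CH=CH on the same two arene carbons, and light should interconvert them through an ortho-quinone methide.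
- Forward order: phloroglucinol and prenal → chromenediol (pyran ring) → bis-MOM chromene → photochemical ring expansion to the 2,5-dihydro-1-benzoxepine (last ring closed) → C7 lithiation/acylation to join the dihydrocaffeoyl chain → global deprotection.
- Stereochemistry: the target has no stereocentre; its only geometric element, the cis C3=C4 ring alkene, is fixed by the ring closure itself.

Key step: step 3

Remark: benzoxepine numbering used throughout is O1, C2H2, C3(CH3), C4H, C5H2, C5a, C6–C9, C9a.

**Route**

Step 1
Reactants: 1 benzene-1,3,5-triol (phloroglucinol); 2 3-methylbut-2-enal (prenal)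
Product: 4 2,2-dimethyl-2H-chromene-5,7-diol, via ortho-quinone methide 3 (not isolated)
Conditions: 1 (3 equiv), ethylenediammonium diacetate (10 mol %), MeCN, 80 °C
Reagents that add atoms: none
Why: Amine-catalysed Knoevenagel-type condensation of a ring carbon of the triol with the iminium ion of prenal should give ortho-quinone methide 3, which closes by oxa-6π-electrocyclization (formal [3+3] chromenylation); the three ring positions are equivalent, so only one mono-chromene exists, and the excess of the cheap, water-soluble triol should hold back a second annulation.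

Step 2
Reactants: 4 2,2-dimethyl-2H-chromene-5,7-diol
Product: 5 5,7-bis(methoxymethoxy)-2,2-dimethyl-2H-chromene
Conditions: MOMCl (2.6 equiv), i-Pr2NEt, CH2Cl2, 0 °C to rt
Reagents that add atoms: chloromethyl methyl ether (MOMCl), COCCl
Why: Williamson-type O-alkylation with excess MOMCl should cap both phenols exhaustively, so no statistical mixture arises, and the basic medium should spare the acid-sensitive chromene.

Step 3
Reactants: 5 5,7-bis(methoxymethoxy)-2,2-dimethyl-2H-chromene
Product: 8 6,8-bis(methoxymethoxy)-3-methyl-2,5-dihydro-1-benzoxepine, via ortho-quinone methide 6 (not isolated), via dienylphenol 7 (not isolated)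
Conditions: hν (UV-B, about 310 nm, Pyrex), degassed MeCN (0.01 M), FEP-coil flow reactor, 20 °C
Reagents that add atoms: none
Why: Excitation of the styrene-type chromophore of 5 should open the pyran C2–O bond (retro-oxa-6π-electrocyclization) to ortho-quinone methide 6, in which one methyl group of the former gem-dimethyl carbon lies over the carbonyl oxygen, so that a [1,7]-hydrogen shift gives Z-dienylphenol 7. Absorbing in the same window, 7 should pass its acidic excited-state phenol proton to the benzylic diene carbon, and the phenoxide/2-methylallyl cation pair should collapse at the primary CH2 terminus, a net 1,4-addition of ArO–H across the diene. The closest known reaction type is the photochemical ring expansion of 5-oxygenated 2,2-dimethyl-2H-chromenes to 3-methyl-2,5-dihydro-1-benzoxepines, which rests on the photochromic ring opening of chromenes and on excited-state proton transfer in ortho-alkenylphenols. The oxepine ring closes in the 7-endo mode by O–C2 bond formation on the s-cis diene; no stereocentre is formed and the C3=C4 alkene is cis because it is born inside the ring. The step needs the [1,7]-shift to compete with thermal 6π re-closure and the oxygen to bond to CH2 and not to the internal allylic carbon (which would give a 2-isopropenyl-2,3-dihydrobenzofuran): re-closure only returns 5 for another excitation, the gem-dimethyl group supplies the hydrogen, the two other oxygens are capped as MOM ethers so that only the oxygen freed from the pyran can close, and 8, having lost the styrene chromophore, should be transparent at the wavelength used and collect as the photostable isomer.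

Step 4
Reactants: 9 3-(3,4-dihydroxyphenyl)propanoic acid
Product: 10 methoxymethyl 3-[3,4-bis(methoxymethoxy)phenyl]propanoate
Conditions: MOMCl (3.5 equiv), i-Pr2NEt, CH2Cl2/DMF, 0 °C to rt
Reagents that add atoms: chloromethyl methyl ether (MOMCl), COCCl
Why: Williamson-type alkylation should cap both phenols and the carboxylate in one operation, the methoxymethyl ester serving as an activated acyl donor for the next step.

Step 5
Reactants: 10 methoxymethyl 3-[3,4-bis(methoxymethoxy)phenyl]propanoate
Product: 11 3-[3,4-bis(methoxymethoxy)phenyl]-N-methoxy-N-methylpropanamide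
Conditions: MeNH(OMe)·HCl, i-PrMgCl, THF, −20 to 0 °C
Reagents that add atoms: N,O-dimethylhydroxylamine hydrochloride, CNOC.Cl
Why: Aminolysis of the activated ester by the chloromagnesium amide of N,O-dimethylhydroxylamine (Weinreb amide formation) should be clean, the aryl MOM ethers being inert to the Grignard base at low temperature.

Step 6
Reactants: 8 6,8-bis(methoxymethoxy)-3-methyl-2,5-dihydro-1-benzoxepine; 11 3-[3,4-bis(methoxymethoxy)phenyl]-N-methoxy-N-methylpropanamide
Product: 14 1-[6,8-bis(methoxymethoxy)-3-methyl-2,5-dihydro-1-benzoxepin-7-yl]-3-[3,4-bis(methoxymethoxy)phenyl]propan-1-one, via aryllithium 12 (not isolated), via lithium hemiaminal alkoxide 13 (not isolated)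
Conditions: n-BuLi (1.05 equiv), TMEDA, THF, −20 to 0 °C; then 11, −78 to 0 °C; aq. NH4Cl
Reagents that add atoms: none
Why: Directed ortho-metalation should remove C7–H, which lies between two lithium-chelating MOM ethers, in preference to C9–H (one MOM ether and the ring oxygen) and to the C5 methylene, and aryllithium 12 should add only once to the Weinreb amide (Weinreb ketone synthesis) because chelate 13 holds until the quench.

Step 7
Reactants: 14 1-[6,8-bis(methoxymethoxy)-3-methyl-2,5-dihydro-1-benzoxepin-7-yl]-3-[3,4-bis(methoxymethoxy)phenyl]propan-1-one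
Product: 15 1-(6,8-dihydroxy-3-methyl-2,5-dihydro-1-benzoxepin-7-yl)-3-(3,4-dihydroxyphenyl)propan-1-one
Conditions: 2 M HCl (aq.)/MeOH, 45 °C
Reagents that add atoms: none
Why: Acid-catalysed transacetalization of the four aryl MOM ethers to dimethoxymethane in methanol should free all phenols, the two acetals flanking the ketone going first with hydrogen-bond assistance, while dilute acid at moderate temperature should leave the trisubstituted ring alkene and the allyl aryl ether intact.

**Compound list**

1 | benzene-1,3,5-triol (phloroglucinol) | Oc1cc(O)cc(O)c1 | starting material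
2 | 3-methylbut-2-enal (prenal) | CC(C)=CC=O | starting material
3 | (6Z)-3,5-dihydroxy-6-(3-methylbut-2-en-1-ylidene)cyclohexa-2,4-dien-1-one (ortho-quinone methide, not isolated) | O=C1C=C(O)C=C(O)/C1=C/C=C(C)C | intermediate
4 | 2,2-dimethyl-2H-chromene-5,7-diol | CC1(C)C=Cc2c(O)cc(O)cc2O1 | intermediate
5 | 5,7-bis(methoxymethoxy)-2,2-dimethyl-2H-chromene | CC1(C)C=Cc2c(OCOC)cc(OCOC)cc2O1 | intermediate
6 | (6Z)-3,5-bis(methoxymethoxy)-6-(3-methylbut-2-en-1-ylidene)cyclohexa-2,4-dien-1-one (ortho-quinone methide, not isolated) | O=C1C=C(OCOC)C=C(OCOC)/C1=C/C=C(C)C | intermediate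
7 | 3,5-bis(methoxymethoxy)-2-[(1Z)-3-methylbuta-1,3-dien-1-yl]phenol (dienylphenol, not isolated) | C=C(C)/C=C\c1c(O)cc(OCOC)cc1OCOC | intermediate
8 | 6,8-bis(methoxymethoxy)-3-methyl-2,5-dihydro-1-benzoxepine | CC1=CCc2c(OCOC)cc(OCOC)cc2OC1 | intermediate
9 | 3-(3,4-dihydroxyphenyl)propanoic acid (dihydrocaffeic acid) | OC(=O)CCc1ccc(O)c(O)c1 | starting material
10 | methoxymethyl 3-[3,4-bis(methoxymethoxy)phenyl]propanoate | COCOC(=O)CCc1ccc(OCOC)c(OCOC)c1 | intermediate
11 | 3-[3,4-bis(methoxymethoxy)phenyl]-N-methoxy-N-methylpropanamide | CON(C)C(=O)CCc1ccc(OCOC)c(OCOC)c1 | intermediate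
12 | [6,8-bis(methoxymethoxy)-3-methyl-2,5-dihydro-1-benzoxepin-7-yl]lithium (not isolated) | CC1=CCc2c(cc(OCOC)c([Li])c2OCOC)OC1 | intermediate
13 | lithium 1-[6,8-bis(methoxymethoxy)-3-methyl-2,5-dihydro-1-benzoxepin-7-yl]-3-[3,4-bis(methoxymethoxy)phenyl]-1-[methoxy(methyl)amino]propan-1-olate (not isolated) | CC1=CCc2c(cc(OCOC)c(C(O[Li])(CCc3ccc(OCOC)c(OCOC)c3)N(C)OC)c2OCOC)OC1 | intermediate
14 | 1-[6,8-bis(methoxymethoxy)-3-methyl-2,5-dihydro-1-benzoxepin-7-yl]-3-[3,4-bis(methoxymethoxy)phenyl]propan-1-one | CC1=CCc2c(cc(OCOC)c(C(=O)CCc3ccc(OCOC)c(OCOC)c3)c2OCOC)OC1 | intermediate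
15 | 1-(6,8-dihydroxy-3-methyl-2,5-dihydro-1-benzoxepin-7-yl)-3-(3,4-dihydroxyphenyl)propan-1-one | CC1=CCc2c(cc(O)c(C(=O)CCc3ccc(O)c(O)c3)c2O)OC1 | target

**Summary**

Total step count: 7. Longest linear sequence: 5 steps (steps 1, 2, 3, 6, 7); steps 4 and 5 make the side-chain fragment.

Steps most likely to fail:

1. Step 3. The photochemical cascade may leak in three ways: light-driven drift of the Z-dienylphenol to its E isomer, which cannot close; oxygen–carbon bond formation at the internal allylic carbon to give a five-membered ring; or photo-oxidation of the electron-rich intermediates. The fallback closes the ring by olefin metathesis. It sets out from 1 and comes back to the route at 8. Twofold O-alkylation of 1 (MOMCl, 2.0 equiv, i-Pr2NEt, DMF; mono- and tris-ethers separated and recycled) should give 3,5-bis(methoxymethoxy)phenol F1. O-Allylation (allyl bromide, K2CO3, acetone) should give 1-(allyloxy)-3,5-bis(methoxymethoxy)benzene F2. Aromatic Claisen rearrangement (N,N-diethylaniline, 190 °C; both ortho positions equivalent) should give 2-allyl-3,5-bis(methoxymethoxy)phenol F3. O-Alkylation with 3-chloro-2-methylprop-1-ene (K2CO3, DMF) should give 2-allyl-1,5-bis(methoxymethoxy)-3-[(2-methylprop-2-en-1-yl)oxy]benzene F4. Ring-closing metathesis with second-generation Grubbs catalyst (CH2Cl2, 40 °C) should then deliver 8.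

2. Step 6. Deprotonation of the benzylic, allylic C5 methylene or of the allyl ether C2 methylene may compete with ring metalation and lead to ring opening or Wittig-type rearrangement of the oxepine. The fallback joins the side chain before the oxepine exists, at the chromene stage where neither methylene is present. It sets out from 5 and comes back at 14. Metalation of 5 between its two MOM ethers (n-BuLi, TMEDA, THF, 0 °C) and addition of 11 should give 1-[5,7-bis(methoxymethoxy)-2,2-dimethyl-2H-chromen-6-yl]-3-[3,4-bis(methoxymethoxy)phenyl]propan-1-one F5. Irradiation of F5 under the conditions of step 3 should then give 14 directly; the ketone, twisted out of the arene plane by its two ortho ethers, should stay a spectator.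

3. Step 7. The slow cleavage of the two non-activated catechol acetals may require acid exposure long enough for methanol to add across the trisubstituted alkene, for the allyl aryl ether to ionise, or for formaldehyde equivalents to alkylate the liberated electron-rich rings. The fallback changes the catechol protection so that no unactivated acetal has to be cleaved. It sets out from 9 (and uses 8) and comes back at 15. Amide coupling of 9 (MeNH(OMe)·HCl, EDC·HCl, N-methylmorpholine, CH2Cl2) should give 3-(3,4-dihydroxyphenyl)-N-methoxy-N-methylpropanamide F6. Silylation (t-BuMe2SiCl, imidazole, DMF) should give 3-{3,4-bis[(tert-butyldimethylsilyl)oxy]phenyl}-N-methoxy-N-methylpropanamide F7. Lithiation of 8 as in step 6 and addition of F7 in place of 11 should give 1-[6,8-bis(methoxymethoxy)-3-methyl-2,5-dihydro-1-benzoxepin-7-yl]-3-{3,4-bis[(tert-butyldimethylsilyl)oxy]phenyl}propan-1-one F8. Tetrabutylammonium fluoride/AcOH in THF at 0 °C should free the catechol to give 1-[6,8-bis(methoxymethoxy)-3-methyl-2,5-dihydro-1-benzoxepin-7-yl]-3-(3,4-dihydroxyphenyl)propan-1-one F9. Brief treatment with 0.5 M HCl in MeOH at 20 °C, enough for the two ketone-flanking acetals, should then give 15.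

**Further compounds**

F1 | step 3 | 3,5-bis(methoxymethoxy)phenol | COCOc1cc(O)cc(OCOC)c1
F2 | step 3 | 1-(allyloxy)-3,5-bis(methoxymethoxy)benzene | C=CCOc1cc(OCOC)cc(OCOC)c1
F3 | step 3 | 2-allyl-3,5-bis(methoxymethoxy)phenol | C=CCc1c(O)cc(OCOC)cc1OCOC
F4 | step 3 | 2-allyl-1,5-bis(methoxymethoxy)-3-[(2-methylprop-2-en-1-yl)oxy]benzene | C=CCc1c(OCC(C)=C)cc(OCOC)cc1OCOC
F5 | step 6 | 1-[5,7-bis(methoxymethoxy)-2,2-dimethyl-2H-chromen-6-yl]-3-[3,4-bis(methoxymethoxy)phenyl]propan-1-one | CC1(C)C=Cc2c(OCOC)c(C(=O)CCc3ccc(OCOC)c(OCOC)c3)c(OCOC)cc2O1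
F6 | step 7 | 3-(3,4-dihydroxyphenyl)-N-methoxy-N-methylpropanamide | CON(C)C(=O)CCc1ccc(O)c(O)c1
F7 | step 7 | 3-{3,4-bis[(tert-butyldimethylsilyl)oxy]phenyl}-N-methoxy-N-methylpropanamide | CON(C)C(=O)CCc1ccc(O[Si](C)(C)C(C)(C)C)c(O[Si](C)(C)C(C)(C)C)c1
F8 | step 7 | 1-[6,8-bis(methoxymethoxy)-3-methyl-2,5-dihydro-1-benzoxepin-7-yl]-3-{3,4-bis[(tert-butyldimethylsilyl)oxy]phenyl}propan-1-one | CC1=CCc2c(cc(OCOC)c(C(=O)CCc3ccc(O[Si](C)(C)C(C)(C)C)c(O[Si](C)(C)C(C)(C)C)c3)c2OCOC)OC1
F9 | step 7 | 1-[6,8-bis(methoxymethoxy)-3-methyl-2,5-dihydro-1-benzoxepin-7-yl]-3-(3,4-dihydroxyphenyl)propan-1-one | CC1=CCc2c(cc(OCOC)c(C(=O)CCc3ccc(O)c(O)c3)c2OCOC)OC1
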